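The bicyclic core is cut at C5–C10 and C8–C9. Ring B (C5–C10) carries a quaternary C9 next to an sp2 ring-fusion carbon C10 whose double bond to C1 lies in ring A, with the C5 and C8 substituents cis: this is what results when a diene C5=C6–C7=C8 adds to the C9=C10 bond of an allene C1=C10=C9. One thermal intramolecular Diels–Alder reaction therefore closes rings A and B, places the C1=C10 alkene and sets C5, C8 and C9. Its precursor is an acyclic (5E,7E)-dienyl allene with the C4 quaternary ester centre, a defined allene axis and the complete C11–C15 side chain.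

Key step: step 17

Remarks before the steps
- Numbering: C1–C20 are the halimane positions of the target (C18 carboxyl carbon on C4, C19 methyl on C4, C17 methyl on C8, C20 methyl on C9, C16 methyl on C13).
- Assumption: pig liver esterase is taken to give the (R)-half-ester 5 from 4, the sense known for methylmalonates whose second chain has five or more atoms; if the (S)-acid formed, the acid arm would be reduced (BH3·SMe2) and the ester arm kept.
- Precursor design: C18 is carried as a 2-(trimethylsilyl)ethyl ester, so the hindered acid is freed by fluoride together with the C15 silyl ether. C15 carries the tert-butyldiphenylsilyl group for stability to periodic acid and heat. C1 is carried as a dioxolane, since an alkene could not be cleaved once the diene is present.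

Step 1
Reactants: 1 dimethyl 2-methylmalonate; 2 2-(2-bromoethyl)-1,3-dioxolane
Product: 4 dimethyl 2-[2-(1,3-dioxolan-2-yl)ethyl]-2-methylmalonate, via sodium enolate 3 (not isolated)
Conditions: NaH, DMF, 0 °C; then 2, 60 °C
Reagents that add atoms: sodium hydride, [Na+].[H-] (sodium kept in 3 only)
Why: SN2 alkylation of a stabilised malonate enolate with a primary bromide assembles C4 with both carboxyl arms, C3, C2 and the masked C1 aldehyde; no stereocentre is formed.

Step 2
Reactants: 4 dimethyl 2-[2-(1,3-dioxolan-2-yl)ethyl]-2-methylmalonate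
Product: 5 (2R)-2-[2-(1,3-dioxolan-2-yl)ethyl]-3-methoxy-2-methyl-3-oxopropanoic acid
Conditions: pig liver esterase, phosphate buffer pH 7.5, DMSO (10% v/v), 25 °C, pH-stat (NaOH); then HCl to pH 3, 0 °C
Reagents that add atoms: water, O
Why: Enzymatic desymmetrisation of an α-methyl-α-alkylmalonate: the esterase hydrolyses one of the two enantiotopic methyl esters and thereby sets C4, which is never touched again.

Step 3
Reactants: 5 (R)-half-ester
Product: 7 (2S)-4-(1,3-dioxolan-2-yl)-2-(hydroxymethyl)-2-methylbutanoic acid, via lithium carboxylate 6 (not isolated)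
Conditions: LiBH4, THF, 0 → 50 °C; then HCl to pH 3, 0 °C
Reagents that add atoms: lithium borohydride, [Li+].[BH4-] (lithium kept in 6 only)
Why: Lithium borohydride reduces esters but not carboxylate salts, so once the acid is converted into 6 only the methyl ester arm (the future C5) is reduced and the stereocentre is unaffected.

Step 4
Reactants: 7 (2S)-hydroxy acid
Product: 8 2-(trimethylsilyl)ethyl (2S)-4-(1,3-dioxolan-2-yl)-2-(hydroxymethyl)-2-methylbutanoate
Conditions: Cl3CC(=NH)OCH2CH2SiMe3, toluene, 100 °C
Reagents that add atoms: 2-(trimethylsilyl)ethyl 2,2,2-trichloroacetimidate, C[Si](C)(C)CCOC(=N)C(Cl)(Cl)Cl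
Why: Promoter-free imidate esterification: the carboxylic acid protonates the imidate and is O-alkylated through the β-silyl-stabilised cation, while the neopentyl alcohol is not acidic enough to react and no carboxyl activation (β-lactone formation) is involved.

Step 5
Reactants: 8 hydroxy ester
Product: 9 2-(trimethylsilyl)ethyl (2S)-4-(1,3-dioxolan-2-yl)-2-formyl-2-methylbutanoate
Conditions: Dess–Martin periodinane, pyridine, CH2Cl2, 0 °C → rt
Reagents that add atoms: none
Why: Dess–Martin oxidation of the neopentyl primary alcohol stops at the aldehyde, which cannot epimerise because C4 is quaternary; pyridine protects the acetal from the acetic acid formed.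

Step 6
Reactants: 9 aldehyde
Product: 10 2-(trimethylsilyl)ethyl (2S,3E)-2-[2-(1,3-dioxolan-2-yl)ethyl]-4-iodo-2-methylbut-3-enoate
Conditions: CrCl2, CHI3, THF/dioxane, 0 °C → rt
Reagents that add atoms: iodoform, IC(I)I
Why: Takai olefination converts hindered aldehydes into (E)-vinyl iodides with high selectivity and tolerates ester and acetal, which fixes the C5=C6 geometry.

Step 7
Reactants: 10 (E)-vinyl iodide; 11 (E)-prop-1-enylboronic acid pinacol ester
Product: 12 2-(trimethylsilyl)ethyl (2S,3E,5E)-2-[2-(1,3-dioxolan-2-yl)ethyl]-2-methylhepta-3,5-dienoate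
Conditions: Pd(PPh3)4 (cat.), K3PO4, THF/H2O, 50 °C
Reagents that add atoms: none
Why: Suzuki–Miyaura coupling proceeds with retention at both alkenyl carbons, so the (5E,7E)-diene geometry is inherited from the two partners.

Step 8
Reactants: 12 diene acetal
Product: 13 2-(trimethylsilyl)ethyl (2S,3E,5E)-2-methyl-2-(3-oxopropyl)hepta-3,5-dienoate
Conditions: 2 M HCl, THF, rt
Reagents that add atoms: water, O
Why: Acid-catalysed acetal hydrolysis frees the C1 aldehyde; the hindered silylethyl ester and the unactivated diene are stable to dilute aqueous acid at room temperature.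

Step 9
Reactants: 14 geraniol
Product: 15 geranyl tert-butyldiphenylsilyl ether [tert-butyl{[(2E)-3,7-dimethylocta-2,6-dien-1-yl]oxy}diphenylsilane]
Conditions: t-BuPh2SiCl, imidazole, DMF, rt
Reagents that add atoms: tert-butyl(chloro)diphenylsilane, CC(C)(C)[Si](Cl)(c1ccccc1)c1ccccc1
Why: Standard silylation of a primary alcohol; this silyl group is chosen because it withstands periodic acid, carbonate, organometallic reagents and the temperature of step 17.

Step 10
Reactants: 15 silyl ether
Product: 16 terminal epoxide of 15, tert-butyl{[(2E)-5-(3,3-dimethyloxiran-2-yl)-3-methylpent-2-en-1-yl]oxy}diphenylsilane (racemic at the oxirane carbon)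
Conditions: mCPBA, NaHCO3, CH2Cl2, −20 → 0 °C
Reagents that add atoms: 3-chloroperoxybenzoic acid, OOC(=O)c1cccc(Cl)c1
Why: Prilezhaev epoxidation prefers the electron-richer terminal trisubstituted alkene over the alkene deactivated by the allylic oxygen; the new centre is racemic and is removed in step 11.

Step 11
Reactants: 16 epoxide
Product: 18 (4E)-6-[(tert-butyldiphenylsilyl)oxy]-4-methylhex-4-enal, via 6,7-diol 17 (not isolated)
Conditions: H5IO6, THF/H2O, 0 °C
Reagents that add atoms: water, O (kept in 17 only)
Why: Periodic acid hydrolyses the epoxide to the vicinal diol and cleaves it at once (glycol cleavage) to the aldehyde and acetone, leaving the (E)-alkene and the acid-stable silyl ether intact.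

Step 12
Reactants: 18 aldehyde
Product: 19 tert-butyl{[(2E)-3-methylhept-2-en-6-yn-1-yl]oxy}diphenylsilane
Conditions: MeC(O)C(N2)P(O)(OMe)2, K2CO3, MeOH, 0 °C → rt
Reagents that add atoms: dimethyl (1-diazo-2-oxopropyl)phosphonate, COP(=O)(OC)C(=[N+]=[N-])C(C)=O
Why: Seyferth–Gilbert homologation with the Ohira–Bestmann reagent turns the aldehyde into the terminal alkyne (the new carbon becomes C10) under mild carbonate conditions that the silyl ether tolerates.

Step 13
Reactants: 19 alkyne; 13 aldehyde
Product: 21 2-(trimethylsilyl)ethyl (2S,3E,5E)-2-[(3RS,8E)-10-{[tert-butyl(diphenyl)silyl]oxy}-3-hydroxy-8-methyldec-8-en-4-yn-1-yl]-2-methylhepta-3,5-dienoate, via lithium acetylide 20 (not isolated)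
Conditions: n-BuLi, THF, −78 °C; then 13, −78 °C; H2O
Reagents that add atoms: n-butyllithium, [Li]CCCC (lithium kept in 20 only)
Why: Acetylide addition to the aldehyde is far faster at −78 °C than attack on the hindered α-quaternary ester; the C1 carbinol centre forms without control and is erased in step 14.

Step 14
Reactants: 21 propargylic alcohol (both C1 epimers)
Product: 22 ynone, 2-(trimethylsilyl)ethyl (2S,3E,5E)-2-[(8E)-10-{[tert-butyl(diphenyl)silyl]oxy}-8-methyl-3-oxodec-8-en-4-yn-1-yl]-2-methylhepta-3,5-dienoate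
Conditions: MnO2, CH2Cl2, rt
Reagents that add atoms: none
Why: Activated manganese dioxide oxidises propargylic alcohols selectively and leaves diene, ester, alkene and silyl ether alone.

Step 15
Reactants: 22 ynone
Product: 23 (1R)-propargylic alcohol, 2-(trimethylsilyl)ethyl (2S,3E,5E)-2-[(3R,8E)-10-{[tert-butyl(diphenyl)silyl]oxy}-3-hydroxy-8-methyldec-8-en-4-yn-1-yl]-2-methylhepta-3,5-dienoate
Conditions: Ru[(R,R)-TsNCH(Ph)CH(Ph)NH](p-cymene) (2 mol%), i-PrOH, rt
Reagents that add atoms: none
Why: Noyori asymmetric transfer hydrogenation of an alkynyl ketone is reagent-controlled; with the alkynyl group in the role that aryl plays in aryl ketones, the (R,R)-diamine catalyst is expected to give the (1R)-alcohol independently of the remote C4 centre.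

Step 16
Reactants: 23 (1R)-propargylic alcohol
Product: 26 dienyl allene, 2-(trimethylsilyl)ethyl (2S,3E,5E)-2-[(3Ra,8E)-10-{[tert-butyl(diphenyl)silyl]oxy}-5,8-dimethyldeca-3,4,8-trien-1-yl]-2-methylhepta-3,5-dienoate (target numbering: 4S, 5E, 7E, allene C1=C10=C9 with Ra axis, 13E), via lithium alkoxide 24 (not isolated), via propargylic mesylate 25 (not isolated)
Conditions: n-BuLi, THF, −78 °C; MsCl, −78 → −50 °C; then MeMgBr/CuBr·SMe2/LiBr (1:1:1), THF, −78 → −30 °C
Reagents that add atoms: n-butyllithium, [Li]CCCC (lithium kept in 24 only); methanesulfonyl chloride, CS(=O)(=O)Cl (kept in 25 only); methylmagnesium bromide, C[Mg]Br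
Why: Copper-mediated anti-SN2′ substitution of a propargylic sulfonate delivers methyl to C9 on the face opposite the departing mesylate, so the (1R) carbinol configuration becomes the (Ra) allene axis; the 1:1 methylcopper reagent at low temperature spares the ester and limits allene racemisation.

Step 17
Reactants: 26 dienyl allene
Product: 27 2-(trimethylsilyl)ethyl (4S,5S,8R,9S,13E)-15-{[tert-butyl(diphenyl)silyl]oxy}halima-1(10),6,13-trien-18-oate
Conditions: toluene (0.01 M, degassed), BHT, 180 °C, sealed tube
Reagents that add atoms: none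
Why: Proposed new method: the diene C5=C6–C7=C8 is expected to add suprafacially, in a concerted thermal [4+2] process, to the C9=C10 bond of the allene, forming C5–C10 and C8–C9 and leaving the orthogonal C1=C10 bond as the ring A alkene; the closest known reaction type is the thermal intramolecular Diels–Alder reaction of allenes that react as dienophiles at the bond remote from the tether, which has not been shown for an unactivated allene with a fully substituted terminus. Ring B (C5–C10) closes as the cycloaddition ring, and ring A (C1–C5, C10) closes in the same event as a six-membered ring through the tether C2–C3–C4 onto the central allene carbon, helped by the gem-disubstituted C4 (Thorpe–Ingold effect). C9 is controlled by the allene axis: the lobes of the C9=C10 bond lie in the H–C1–C2 plane, the tether can bring the diene only to the C2 face, and the (Ra) axis then decides on which side methyl and chain come to lie. C5 and C8 are made cis to each other by the (E,E)-diene geometry, and their sense relative to C9 follows from the orientation in which the C9 methyl, not the C11 chain, sits under C6–C7; the axis alone does not fix this, and the preference rests only on the smaller size of methyl and on the bulky C18 ester taking the open position above the diene instead of eclipsing C5=C6, so some (5R,8S)-diastereomer is expected and would be removed by chromatography. The step also needs C9=C10 to react in preference to C1=C10, which is expected because closure at C1 would demand a five-membered ring with an exocyclic alkylidene and because both faces of the C1=C10 bond are screened by the two C9 substituents.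

Step 18
Reactants: 27 cycloadduct
Product: 28 2-(trimethylsilyl)ethyl (4S,5S,8R,9S,13E)-15-{[tert-butyl(diphenyl)silyl]oxy}halima-1(10),13-dien-18-oate
Conditions: 2-O2NC6H4SO2NHNH2, Et3N, CH2Cl2, rt
Reagents that add atoms: none
Why: Diimide reduction (concerted syn transfer of two hydrogens) is very sensitive to substitution, so the cis-disubstituted C6=C7 bond is reduced while the trisubstituted C1=C10 and C13=C14 bonds remain; no stereocentre is created.

Step 19
Reactants: 28 silyl ether silylethyl ester
Product: 29 (4S,5S,8R,9S,13E)-15-hydroxyhalima-1(10),13-dien-18-oic acid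
Conditions: Bu4NF, THF, rt → 45 °C; then dilute HCl (pH 3)
Reagents that add atoms: none
Why: Fluoride attacks silicon in both groups: the silyl ether is cleaved directly and the 2-(trimethylsilyl)ethyl ester fragments to ethene and the carboxylate, a process that does not depend on access to the hindered C18 carbonyl.

Step 20
Reactants: 29 hydroxy acid
Product: 30 (4S,5S,8R,9S,13E)-15-(propanoyloxy)halima-1(10),13-dien-18-oic acid (target, CNP0223570.1)
Conditions: (EtCO)2O, pyridine, 0 °C → rt; aqueous work-up
Reagents that add atoms: propanoic anhydride, CCC(=O)OC(=O)CC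
Why: Acylation with an anhydride in pyridine esterifies the primary allylic alcohol, whereas the hindered tertiary carboxylic acid is returned free after aqueous work-up.

Compound list
1 | dimethyl 2-methylmalonate | COC(=O)C(C)C(=O)OC | starting material
2 | 2-(2-bromoethyl)-1,3-dioxolane | BrCCC1OCCO1 | starting material
3 | sodium enolate of 1 (not isolated) | [Na+].COC(=O)[C-](C)C(=O)OC | intermediate
4 | dimethyl 2-[2-(1,3-dioxolan-2-yl)ethyl]-2-methylmalonate | COC(=O)C(C)(CCC1OCCO1)C(=O)OC | intermediate
5 | (2R)-2-[2-(1,3-dioxolan-2-yl)ethyl]-3-methoxy-2-methyl-3-oxopropanoic acid | COC(=O)[C@@](C)(C(=O)O)CCC1OCCO1 | intermediate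
6 | lithium carboxylate of 5 (not isolated) | [Li+].COC(=O)[C@@](C)(C(=O)[O-])CCC1OCCO1 | intermediate
7 | (2S)-4-(1,3-dioxolan-2-yl)-2-(hydroxymethyl)-2-methylbutanoic acid | OC[C@@](C)(C(=O)O)CCC1OCCO1 | intermediate
8 | 2-(trimethylsilyl)ethyl (2S)-4-(1,3-dioxolan-2-yl)-2-(hydroxymethyl)-2-methylbutanoate | OC[C@@](C)(C(=O)OCC[Si](C)(C)C)CCC1OCCO1 | intermediate
9 | 2-(trimethylsilyl)ethyl (2S)-4-(1,3-dioxolan-2-yl)-2-formyl-2-methylbutanoate | O=C[C@@](C)(C(=O)OCC[Si](C)(C)C)CCC1OCCO1 | intermediate
10 | 2-(trimethylsilyl)ethyl (2S,3E)-2-[2-(1,3-dioxolan-2-yl)ethyl]-4-iodo-2-methylbut-3-enoate | I/C=C/[C@@](C)(C(=O)OCC[Si](C)(C)C)CCC1OCCO1 | intermediate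
11 | 4,4,5,5-tetramethyl-2-[(E)-prop-1-enyl]-1,3,2-dioxaborolane | C/C=C/B1OC(C)(C)C(C)(C)O1 | starting material
12 | 2-(trimethylsilyl)ethyl (2S,3E,5E)-2-[2-(1,3-dioxolan-2-yl)ethyl]-2-methylhepta-3,5-dienoate | C/C=C/C=C/[C@@](C)(C(=O)OCC[Si](C)(C)C)CCC1OCCO1 | intermediate
13 | 2-(trimethylsilyl)ethyl (2S,3E,5E)-2-methyl-2-(3-oxopropyl)hepta-3,5-dienoate | C/C=C/C=C/[C@@](C)(C(=O)OCC[Si](C)(C)C)CCC=O | intermediate
14 | geraniol | CC(C)=CCC/C(C)=C/CO | starting material
15 | tert-butyl{[(2E)-3,7-dimethylocta-2,6-dien-1-yl]oxy}diphenylsilane | CC(C)=CCC/C(C)=C/CO[Si](c1ccccc1)(c1ccccc1)C(C)(C)C | intermediate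
16 | tert-butyl{[(2E)-5-(3,3-dimethyloxiran-2-yl)-3-methylpent-2-en-1-yl]oxy}diphenylsilane (racemic) | CC1(C)OC1CC/C(C)=C/CO[Si](c1ccccc1)(c1ccccc1)C(C)(C)C | intermediate
17 | (6E)-8-{[tert-butyl(diphenyl)silyl]oxy}-2,6-dimethyloct-6-ene-2,3-diol (racemic, not isolated) | CC(C)(O)C(O)CC/C(C)=C/CO[Si](c1ccccc1)(c1ccccc1)C(C)(C)C | intermediate
18 | (4E)-6-{[tert-butyl(diphenyl)silyl]oxy}-4-methylhex-4-enal | O=CCC/C(C)=C/CO[Si](c1ccccc1)(c1ccccc1)C(C)(C)C | intermediate
19 | tert-butyl{[(2E)-3-methylhept-2-en-6-yn-1-yl]oxy}diphenylsilane | C#CCC/C(C)=C/CO[Si](c1ccccc1)(c1ccccc1)C(C)(C)C | intermediate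
20 | lithium acetylide of 19 (not isolated) | [Li]C#CCC/C(C)=C/CO[Si](c1ccccc1)(c1ccccc1)C(C)(C)C | intermediate
21 | propargylic alcohol, both C1 epimers, (4S,5E,7E,13E) | C/C=C/C=C/[C@@](C)(C(=O)OCC[Si](C)(C)C)CCC(O)C#CCC/C(C)=C/CO[Si](c1ccccc1)(c1ccccc1)C(C)(C)C | intermediate
22 | ynone (C1 ketone), (4S,5E,7E,13E) | C/C=C/C=C/[C@@](C)(C(=O)OCC[Si](C)(C)C)CCC(=O)C#CCC/C(C)=C/CO[Si](c1ccccc1)(c1ccccc1)C(C)(C)C | intermediate
23 | (1R)-propargylic alcohol, (1R,4S,5E,7E,13E) | C/C=C/C=C/[C@@](C)(C(=O)OCC[Si](C)(C)C)CC[C@@H](O)C#CCC/C(C)=C/CO[Si](c1ccccc1)(c1ccccc1)C(C)(C)C | intermediate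
24 | lithium alkoxide of 23 (not isolated) | C/C=C/C=C/[C@@](C)(C(=O)OCC[Si](C)(C)C)CC[C@@H](O[Li])C#CCC/C(C)=C/CO[Si](c1ccccc1)(c1ccccc1)C(C)(C)C | intermediate
25 | (1R)-propargylic methanesulfonate of 23 (not isolated) | C/C=C/C=C/[C@@](C)(C(=O)OCC[Si](C)(C)C)CC[C@@H](OS(C)(=O)=O)C#CCC/C(C)=C/CO[Si](c1ccccc1)(c1ccccc1)C(C)(C)C | intermediate
26 | (E,E)-dienyl allene, 2-(trimethylsilyl)ethyl (2S,3E,5E)-2-[(3Ra,8E)-10-{[tert-butyl(diphenyl)silyl]oxy}-5,8-dimethyldeca-3,4,8-trien-1-yl]-2-methylhepta-3,5-dienoate | C/C=C/C=C/[C@@](C)(C(=O)OCC[Si](C)(C)C)CCC([H])=[C@]=C(C)CC/C(C)=C/CO[Si](c1ccccc1)(c1ccccc1)C(C)(C)C | intermediate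
27 | 2-(trimethylsilyl)ethyl (4S,5S,8R,9S,13E)-15-{[tert-butyl(diphenyl)silyl]oxy}halima-1(10),6,13-trien-18-oate | CC(C)(C)[Si](c1ccccc1)(c1ccccc1)OC/C=C(\C)CC[C@]1(C)C2=CCC[C@](C)(C(=O)OCC[Si](C)(C)C)[C@H]2C=C[C@H]1C | intermediate
28 | 2-(trimethylsilyl)ethyl (4S,5S,8R,9S,13E)-15-{[tert-butyl(diphenyl)silyl]oxy}halima-1(10),13-dien-18-oate | CC(C)(C)[Si](c1ccccc1)(c1ccccc1)OC/C=C(\C)CC[C@]1(C)C2=CCC[C@](C)(C(=O)OCC[Si](C)(C)C)[C@H]2CC[C@H]1C | intermediate
29 | (4S,5S,8R,9S,13E)-15-hydroxyhalima-1(10),13-dien-18-oic acid | OC/C=C(\C)CC[C@]1(C)C2=CCC[C@](C)(C(=O)O)[C@H]2CC[C@H]1C | intermediate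
30 | (4S,5S,8R,9S,13E)-15-(propanoyloxy)halima-1(10),13-dien-18-oic acid | CCC(=O)OC/C=C(\C)CC[C@]1(C)C2=CCC[C@](C)(C(=O)O)[C@H]2CC[C@H]1C | target

Total step count: 20. Longest linear sequence: 16 steps (steps 1–8, then 13–20).

Steps most likely to fail

1. Step 17 (bears the label). The cycloaddition may not occur at the fully substituted C9 terminus before thermal decomposition sets in. The diene may add to the C1=C10 bond instead, closing a five-membered ring. The methyl-under-diene orientation may not be preferred, which would show as poor endo/exo discrimination and low diastereoselectivity at C5 and C8. The fallback uses known chemistry, sets out from aldehyde 13 and alkyne 19 and returns at 27; it replaces the allene by an enone dienophile. Negishi carboalumination of 19 (AlMe3, Cp2ZrCl2, CH2Cl2), conversion of the (E)-alkenylalane into its alanate (n-BuLi) and addition to 13 would give the (E)-allylic alcohol F1. Dess–Martin oxidation would give the (E)-enone F2, in which the C9 methyl is cis to the carbonyl. An intramolecular Diels–Alder reaction of this deca-1,7,9-trien-3-one type (toluene, 160 °C, or Et2AlCl, CH2Cl2, −20 °C) through the tether-endo transition state would give the cis-fused octalone F3, with the C9 methyl cis to the C8 methyl. Formation of the more substituted enol triflate F4 (Tf2O, 2,6-di-tert-butyl-4-methylpyridine, CH2Cl2) and reduction (Pd(OAc)2, PPh3, HCO2H, Bu3N, DMF, 60 °C) would return 27. Only C4 then biases the diene face, so a separation of diastereomers has to be accepted.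

2. Step 2. The enzyme may discriminate the two enantiotopic ester groups poorly (low enantiomeric purity at C4) or in the opposite sense. The fallback sets out from 4 and returns at 5, using resolution instead of desymmetrisation. Half-saponification of 4 (KOH, one equivalent, MeOH, 0 °C) would give the racemic half-ester F5. Crystallisation of its salt with 1-phenylethylamine, whichever enantiomer makes the wanted diastereomer the less soluble one, would give the (R)-acid salt F6. Acidification returns 5.

3. Step 16. Direct SN2 methylation at C1 may compete, syn delivery may leak through, or excess organocopper may racemise the allene by electron transfer; each would erode the axis that controls C9. The fallback sets out from 23 and returns at 26, using a palladium route instead of the copper one. Acylation (ClCO2Me, pyridine, CH2Cl2, 0 °C) would give the (1R)-propargylic methyl carbonate F7. Coupling with MeZnCl and Pd(PPh3)4 (zerovalent palladium, THF, 0 °C) proceeds by anti oxidative addition to an allenylpalladium species, transmetalation and reductive elimination with retention, which gives the same (Ra)-allene 26.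

Further compounds
F1 | step 17 | 2-(trimethylsilyl)ethyl (2S,3E,5E)-2-[(3RS,4E,8E)-10-{[tert-butyl(diphenyl)silyl]oxy}-3-hydroxy-5,8-dimethyldeca-4,8-dien-1-yl]-2-methylhepta-3,5-dienoate | C/C=C/C=C/[C@@](C)(C(=O)OCC[Si](C)(C)C)CCC(O)/C=C(\C)CC/C(C)=C/CO[Si](c1ccccc1)(c1ccccc1)C(C)(C)C
F2 | step 17 | 2-(trimethylsilyl)ethyl (2S,3E,5E)-2-[(4E,8E)-10-{[tert-butyl(diphenyl)silyl]oxy}-5,8-dimethyl-3-oxodeca-4,8-dien-1-yl]-2-methylhepta-3,5-dienoate | C/C=C/C=C/[C@@](C)(C(=O)OCC[Si](C)(C)C)CCC(=O)/C=C(\C)CC/C(C)=C/CO[Si](c1ccccc1)(c1ccccc1)C(C)(C)C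
F3 | step 17 | 2-(trimethylsilyl)ethyl (4S,5S,8R,9S,10S,13E)-15-{[tert-butyl(diphenyl)silyl]oxy}-1-oxohalima-6,13-dien-18-oate (cis-fused, 10-H cis to 5-H) | CC(C)(C)[Si](c1ccccc1)(c1ccccc1)OC/C=C(\C)CC[C@]1(C)[C@H]2C(=O)CC[C@](C)(C(=O)OCC[Si](C)(C)C)[C@H]2C=C[C@H]1C
F4 | step 17 | 1-(trifluoromethanesulfonyloxy) derivative of 27 (enol triflate at C1=C10, other centres as in 27) | CC(C)(C)[Si](c1ccccc1)(c1ccccc1)OC/C=C(\C)CC[C@]1(C)C2=C(OS(=O)(=O)C(F)(F)F)CC[C@](C)(C(=O)OCC[Si](C)(C)C)[C@H]2C=C[C@H]1C
F5 | step 2 | racemic 2-[2-(1,3-dioxolan-2-yl)ethyl]-3-methoxy-2-methyl-3-oxopropanoic acid | COC(=O)C(C)(C(=O)O)CCC1OCCO1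
F6 | step 2 | 1-phenylethylammonium salt of (R)-acid 5 (single amine enantiomer, its stereocentre left unspecified in the SMILES) | COC(=O)[C@@](C)(C(=O)[O-])CCC1OCCO1.CC([NH3+])c1ccccc1
F7 | step 16 | (1R)-propargylic methyl carbonate of 23 | C/C=C/C=C/[C@@](C)(C(=O)OCC[Si](C)(C)C)CC[C@@H](OC(=O)OC)C#CCC/C(C)=C/CO[Si](c1ccccc1)(c1ccccc1)C(C)(C)C
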